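**Retrosynthetic overview**
- The target comes from fluoride removal of two aryl TIPS ethers and a TMSE ester, after aldehyde-selective reduction of an (E)-2-methyl enal made by Wittig olefination of a ring-bound propanal.
- Key step: Claisen rearrangement of the vinyl ether of a 5-hydroxy-6-methyleneoxepane makes the C6–CH2 side-chain bond and moves the double bond into the ring (C5=C6).
- The oxepane is closed at C5–C6 by an intramolecular Nozaki–Hiyama–Kishi reaction of a 2-bromoallyl ether onto an aldehyde; that aldehyde and the aryl ketone are unmasked together from two alkenes.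
- The quaternary C2 is set by Seebach alkylation (self-regeneration of the stereocentre) of the cis pivaldehyde acetal of (S)-2-hydroxyhex-5-enoic acid, made from the L-glutamic-acid-derived lactone acid.
- Ring order: the arene is bought (bromohydroquinone), the oxepane is formed by the NHK closure, and its ring alkene is installed by the Claisen step.

Assumption: 1, 2, 4, 7, 9, 10, 13, 17, 19, 23 and 26 are taken as catalogue compounds; organic reagents that contribute atoms are numbered like starting materials, inorganic ones are given by name and SMILES in the reagent line.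

**Step 1**
Reactants: 1 2-bromobenzene-1,4-diol; 2 chlorotriisopropylsilane
Product: 3 2-bromo-1,4-bis(triisopropylsilyloxy)benzene
Conditions: TIPSCl (2.5 equiv), imidazole (5 equiv), DMF, 40 °C
Reagents that add atoms: chlorotriisopropylsilane (2), CC(C)[Si](Cl)(C(C)C)C(C)C
Why: Imidazole-promoted O-silylation protects both phenols as TIPS ethers that tolerate bases and organometallics and are removed by fluoride at the end.

**Step 2**
Reactants: 3 aryl bromide; 4 prop-2-yn-1-ol
Product: 6 2-[2,5-bis(triisopropylsilyloxy)phenyl]prop-2-en-1-ol, via aryl Grignard reagent 5 (not isolated)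
Conditions: Mg, THF, 50 °C; then 4 premixed with i-PrMgCl (1 equiv), CuI (10 mol %), THF, 0 → 45 °C; aq. NH4Cl
Reagents that add atoms: prop-2-yn-1-ol (4), C#CCO; magnesium, [Mg] (stays only in 5)
Why: Grignard formation followed by copper-catalysed anti-carbomagnesiation of the propargylic alkoxide puts the aryl group on the internal alkyne carbon and gives the 2-arylallyl alcohol.

**Step 3**
Reactants: 6 allylic alcohol; 7 tetrabromomethane
Product: 8 2-(3-bromoprop-1-en-2-yl)-1,4-bis(triisopropylsilyloxy)benzene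
Conditions: CBr4, PPh3, CH2Cl2, 0 °C
Reagents that add atoms: tetrabromomethane (7), BrC(Br)(Br)Br
Why: The Appel reaction converts the primary allylic alcohol into the bromide under neutral conditions that spare the silyl ethers and the styrene.

**Step 4**
Reactants: 9 (S)-5-oxotetrahydrofuran-2-carboxylic acid; 10 methyltriphenylphosphonium bromide
Product: 12 (S)-2-hydroxyhex-5-enoic acid, via lactol acid 11 (not isolated)
Conditions: DIBAL-H (2.2 equiv), THF, −78 °C; then Ph3P=CH2 (3.5 equiv, from 10 and KOt-Bu), −78 °C → rt; base/acid extraction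
Reagents that add atoms: methyltriphenylphosphonium bromide (10), C[P+](c1ccccc1)(c1ccccc1)c1ccccc1.[Br-]
Why: DIBAL-H first masks the acid as its aluminium carboxylate and then reduces the lactone to the lactolate, whose open hydroxy-aldehyde form undergoes Wittig methylenation in the same pot without touching the bought-in C2 stereocentre.

**Step 5**
Reactants: 12 hydroxy acid; 13 2,2-dimethylpropanal
Product: 14 (2S,5S)-5-(but-3-en-1-yl)-2-tert-butyl-1,3-dioxolan-4-one
Conditions: t-BuCHO (2 equiv), TsOH·H2O (cat.), H2SO4 (cat.), pentane, reflux, Dean–Stark; chromatography to remove the minor trans isomer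
Reagents that add atoms: 2,2-dimethylpropanal (13), CC(C)(C)C=O
Why: Seebach acetalisation under equilibrating conditions lets the hydroxy-acid stereocentre place the tert-butyl group cis to the side chain, creating the temporary acetal stereocentre.

**Step 6**
Reactants: 14 dioxolanone; 8 allylic bromide
Product: 16 (2S,5R)-5-{2-[2,5-bis(triisopropylsilyloxy)phenyl]prop-2-en-1-yl}-5-(but-3-en-1-yl)-2-tert-butyl-1,3-dioxolan-4-one, via lithium enolate 15 (not isolated)
Conditions: LDA (1.1 equiv), THF, −78 °C; then 8, DMPU, −78 → −40 °C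
Reagents that add atoms: lithium diisopropylamide, [Li+].CC(C)[N-]C(C)C (lithium stays only in 15)
Why: In the planar enolate only the acetal centre remains, and its tert-butyl group shields one face, so SN2 alkylation by the allylic bromide occurs trans to it and regenerates the α-carbon as the (R)-quaternary centre with net retention (self-regeneration of stereocentres).

**Step 7**
Reactants: 16 alkylated dioxolanone; 17 2-(trimethylsilyl)ethanol
Product: 18 2-(trimethylsilyl)ethyl (2R)-2-{2-[2,5-bis(triisopropylsilyloxy)phenyl]prop-2-en-1-yl}-2-hydroxyhex-5-enoate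
Conditions: TMSCH2CH2OH (5 equiv), NaH (0.2 equiv), THF, 0 °C → rt
Reagents that add atoms: 2-(trimethylsilyl)ethanol (17), C[Si](C)(C)CCO
Why: Alkoxide-catalysed transesterification opens the acylal, expels pivaldehyde and leaves the tertiary α-hydroxy ester as a fluoride-cleavable TMSE ester with the stereocentre untouched.

**Step 8**
Reactants: 18 tertiary alcohol; 19 2,3-dibromoprop-1-ene
Product: 20 2-(trimethylsilyl)ethyl (2R)-2-{2-[2,5-bis(triisopropylsilyloxy)phenyl]prop-2-en-1-yl}-2-[(2-bromoprop-2-en-1-yl)oxy]hex-5-enoate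
Conditions: NaH (1.5 equiv), Bu4NI (cat.), DMF, 0 °C; then 19 (3 equiv), 0 °C → rt
Reagents that add atoms: 2,3-dibromoprop-1-ene (19), C=C(Br)CBr
Why: Williamson etherification with the reactive allylic bromide is safe here because both future carbonyl groups are still alkenes, so the tertiary alkoxide has no retro-aldol or β-elimination pathway.

**Step 9**
Reactants: 20 triene ether
Product: 21 2-(trimethylsilyl)ethyl (2R)-2-{2-[2,5-bis(triisopropylsilyloxy)phenyl]-2-oxoethyl}-2-[(2-bromoprop-2-en-1-yl)oxy]-5-oxopentanoate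
Conditions: OsO4 (4 mol %), NaIO4 (6 equiv), 2,6-lutidine, dioxane/H2O (3:1), rt
Reagents that add atoms: sodium periodate, [Na+].[O-]I(=O)(=O)=O; osmium tetroxide, O=[Os](=O)(=O)=O
Why: Lemieux–Johnson oxidative cleavage converts the two electron-rich alkenes into the C5 aldehyde and the aryl ketone in one operation, while the electron-poor vinyl bromide is dihydroxylated far more slowly.

**Step 10**
Reactants: 21 keto aldehyde
Product: 22 2-(trimethylsilyl)ethyl (2R)-2-{2-[2,5-bis(triisopropylsilyloxy)phenyl]-2-oxoethyl}-5-hydroxy-6-methylideneoxepane-2-carboxylate (C5 epimer mixture)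
Conditions: CrCl2 (8 equiv), NiCl2 (2 mol %), degassed DMF (0.005 M), rt
Reagents that add atoms: none
Why: The intramolecular Nozaki–Hiyama–Kishi reaction adds the C–Br carbon chemoselectively to the aldehyde, not to the hindered aryl ketone or the ester, closing the oxepane; the new carbinol centre is uncontrolled but is erased in step 11.

**Step 11**
Reactants: 22 allylic alcohol; 23 ethoxyethene
Product: 25 2-(trimethylsilyl)ethyl (2R)-2-{2-[2,5-bis(triisopropylsilyloxy)phenyl]-2-oxoethyl}-6-(3-oxopropyl)-2,3,4,7-tetrahydrooxepine-2-carboxylate, via allyl vinyl ether 24 (not isolated)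
Conditions: Hg(OAc)2 (0.3 equiv), ethyl vinyl ether (solvent), reflux; evaporate; PhMe, Et3N (cat.), 130 °C, sealed tube
Reagents that add atoms: ethoxyethene (23), C=COCC
Why: Hg(II)-catalysed transvinylation followed by the Claisen [3,3]-sigmatropic rearrangement bonds the vinyl terminus to the exocyclic methylene carbon, which forges the C6–CH2 side-chain bond, places the double bond in the ring (cis by ring constraint) and removes the C5 stereocentre.

**Step 12**
Reactants: 25 aldehyde; 26 2-(triphenylphosphoranylidene)propanal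
Product: 27 2-(trimethylsilyl)ethyl (2R)-2-{2-[2,5-bis(triisopropylsilyloxy)phenyl]-2-oxoethyl}-6-[(3E)-4-methyl-5-oxopent-3-en-1-yl]-2,3,4,7-tetrahydrooxepine-2-carboxylate
Conditions: 26 (1.5 equiv), PhMe, 90 °C
Reagents that add atoms: 2-(triphenylphosphoranylidene)propanal (26), CC(C=O)=P(c1ccccc1)(c1ccccc1)c1ccccc1
Why: Wittig olefination with the stabilised α-methyl ylide reacts only with the aldehyde (not the ketone) and gives the (E)-2-methyl enal, as expected for a stabilised ylide.

**Step 13**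
Reactants: 27 enal
Product: 28 2-(trimethylsilyl)ethyl (2R)-2-{2-[2,5-bis(triisopropylsilyloxy)phenyl]-2-oxoethyl}-6-[(3E)-5-hydroxy-4-methylpent-3-en-1-yl]-2,3,4,7-tetrahydrooxepine-2-carboxylate
Conditions: NaBH4 (1 equiv), MeOH/CH2Cl2 (1:1), −78 °C
Reagents that add atoms: none
Why: Low-temperature borohydride 1,2-reduction takes the aldehyde selectively over the hindered, electron-rich aryl ketone and the ester, giving the (E)-allylic alcohol without touching the alkene geometry.

**Step 14**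
Reactants: 28 protected target
Product: 29 (2R)-2-[2-(2,5-dihydroxyphenyl)-2-oxoethyl]-6-[(3E)-5-hydroxy-4-methylpent-3-en-1-yl]-2,3,4,7-tetrahydrooxepine-2-carboxylic acid
Conditions: TBAF (5 equiv), degassed THF, 0 °C → rt; aq. NH4Cl (pH about 4)
Reagents that add atoms: none
Why: Fluoride-mediated global desilylation cleaves both aryl TIPS ethers and fragments the TMSE ester (β-elimination) to the free acid under conditions mild enough for the β-alkoxy ketone and the hydroquinone.

**Compound list**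
1 | 2-bromobenzene-1,4-diol | Oc1ccc(O)c(Br)c1 | starting material
2 | chlorotriisopropylsilane | CC(C)[Si](Cl)(C(C)C)C(C)C | starting material
3 | 2-bromo-1,4-bis(triisopropylsilyloxy)benzene | Brc1cc(O[Si](C(C)C)(C(C)C)C(C)C)ccc1O[Si](C(C)C)(C(C)C)C(C)C | intermediate
4 | prop-2-yn-1-ol | C#CCO | starting material
5 | [2,5-bis(triisopropylsilyloxy)phenyl]magnesium bromide | Br[Mg]c1cc(O[Si](C(C)C)(C(C)C)C(C)C)ccc1O[Si](C(C)C)(C(C)C)C(C)C | intermediate
6 | 2-[2,5-bis(triisopropylsilyloxy)phenyl]prop-2-en-1-ol | C=C(CO)c1cc(O[Si](C(C)C)(C(C)C)C(C)C)ccc1O[Si](C(C)C)(C(C)C)C(C)C | intermediate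
7 | tetrabromomethane | BrC(Br)(Br)Br | starting material
8 | 2-(3-bromoprop-1-en-2-yl)-1,4-bis(triisopropylsilyloxy)benzene | C=C(CBr)c1cc(O[Si](C(C)C)(C(C)C)C(C)C)ccc1O[Si](C(C)C)(C(C)C)C(C)C | intermediate
9 | (S)-5-oxotetrahydrofuran-2-carboxylic acid | OC(=O)[C@@H]1CCC(=O)O1 | starting material
10 | methyltriphenylphosphonium bromide | C[P+](c1ccccc1)(c1ccccc1)c1ccccc1.[Br-] | starting material
11 | (2S)-5-hydroxytetrahydrofuran-2-carboxylic acid (lactol, anomer mixture, present as its aluminium salt) | OC(=O)[C@@H]1CCC(O)O1 | intermediate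
12 | (S)-2-hydroxyhex-5-enoic acid | C=CCC[C@H](O)C(=O)O | intermediate
13 | 2,2-dimethylpropanal | CC(C)(C)C=O | starting material
14 | (2S,5S)-5-(but-3-en-1-yl)-2-tert-butyl-1,3-dioxolan-4-one (cis) | C=CCC[C@@H]1O[C@H](C(C)(C)C)OC1=O | intermediate
15 | lithium (2S)-5-(but-3-en-1-yl)-2-tert-butyl-1,3-dioxol-4-olate | C=CCCC1=C(O[Li])O[C@@H](C(C)(C)C)O1 | intermediate
16 | (2S,5R)-5-{2-[2,5-bis(triisopropylsilyloxy)phenyl]prop-2-en-1-yl}-5-(but-3-en-1-yl)-2-tert-butyl-1,3-dioxolan-4-one | C=CCC[C@]1(CC(=C)c2cc(O[Si](C(C)C)(C(C)C)C(C)C)ccc2O[Si](C(C)C)(C(C)C)C(C)C)O[C@H](C(C)(C)C)OC1=O | intermediate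
17 | 2-(trimethylsilyl)ethanol | C[Si](C)(C)CCO | starting material
18 | 2-(trimethylsilyl)ethyl (2R)-2-{2-[2,5-bis(triisopropylsilyloxy)phenyl]prop-2-en-1-yl}-2-hydroxyhex-5-enoate | C=CCC[C@@](O)(CC(=C)c1cc(O[Si](C(C)C)(C(C)C)C(C)C)ccc1O[Si](C(C)C)(C(C)C)C(C)C)C(=O)OCC[Si](C)(C)C | intermediate
19 | 2,3-dibromoprop-1-ene | C=C(Br)CBr | starting material
20 | 2-(trimethylsilyl)ethyl (2R)-2-{2-[2,5-bis(triisopropylsilyloxy)phenyl]prop-2-en-1-yl}-2-[(2-bromoprop-2-en-1-yl)oxy]hex-5-enoate | C=CCC[C@@](OCC(Br)=C)(CC(=C)c1cc(O[Si](C(C)C)(C(C)C)C(C)C)ccc1O[Si](C(C)C)(C(C)C)C(C)C)C(=O)OCC[Si](C)(C)C | intermediate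
21 | 2-(trimethylsilyl)ethyl (2R)-2-{2-[2,5-bis(triisopropylsilyloxy)phenyl]-2-oxoethyl}-2-[(2-bromoprop-2-en-1-yl)oxy]-5-oxopentanoate | O=CCC[C@@](OCC(Br)=C)(CC(=O)c1cc(O[Si](C(C)C)(C(C)C)C(C)C)ccc1O[Si](C(C)C)(C(C)C)C(C)C)C(=O)OCC[Si](C)(C)C | intermediate
22 | 2-(trimethylsilyl)ethyl (2R)-2-{2-[2,5-bis(triisopropylsilyloxy)phenyl]-2-oxoethyl}-5-hydroxy-6-methylideneoxepane-2-carboxylate (C5 epimers) | OC1CC[C@@](CC(=O)c2cc(O[Si](C(C)C)(C(C)C)C(C)C)ccc2O[Si](C(C)C)(C(C)C)C(C)C)(C(=O)OCC[Si](C)(C)C)OCC1=C | intermediate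
23 | ethoxyethene (ethyl vinyl ether) | C=COCC | starting material
24 | 2-(trimethylsilyl)ethyl (2R)-2-{2-[2,5-bis(triisopropylsilyloxy)phenyl]-2-oxoethyl}-5-(ethenyloxy)-6-methylideneoxepane-2-carboxylate (C5 epimers) | C=COC1CC[C@@](CC(=O)c2cc(O[Si](C(C)C)(C(C)C)C(C)C)ccc2O[Si](C(C)C)(C(C)C)C(C)C)(C(=O)OCC[Si](C)(C)C)OCC1=C | intermediate
25 | 2-(trimethylsilyl)ethyl (2R)-2-{2-[2,5-bis(triisopropylsilyloxy)phenyl]-2-oxoethyl}-6-(3-oxopropyl)-2,3,4,7-tetrahydrooxepine-2-carboxylate | O=CCCC1=CCC[C@@](CC(=O)c2cc(O[Si](C(C)C)(C(C)C)C(C)C)ccc2O[Si](C(C)C)(C(C)C)C(C)C)(C(=O)OCC[Si](C)(C)C)OC1 | intermediate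
26 | 2-(triphenylphosphoranylidene)propanal | CC(C=O)=P(c1ccccc1)(c1ccccc1)c1ccccc1 | starting material
27 | 2-(trimethylsilyl)ethyl (2R)-2-{2-[2,5-bis(triisopropylsilyloxy)phenyl]-2-oxoethyl}-6-[(3E)-4-methyl-5-oxopent-3-en-1-yl]-2,3,4,7-tetrahydrooxepine-2-carboxylate | C/C(=C\CCC1=CCC[C@@](CC(=O)c2cc(O[Si](C(C)C)(C(C)C)C(C)C)ccc2O[Si](C(C)C)(C(C)C)C(C)C)(C(=O)OCC[Si](C)(C)C)OC1)C=O | intermediate
28 | 2-(trimethylsilyl)ethyl (2R)-2-{2-[2,5-bis(triisopropylsilyloxy)phenyl]-2-oxoethyl}-6-[(3E)-5-hydroxy-4-methylpent-3-en-1-yl]-2,3,4,7-tetrahydrooxepine-2-carboxylate | C/C(=C\CCC1=CCC[C@@](CC(=O)c2cc(O[Si](C(C)C)(C(C)C)C(C)C)ccc2O[Si](C(C)C)(C(C)C)C(C)C)(C(=O)OCC[Si](C)(C)C)OC1)CO | intermediate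
29 | (2R)-2-[2-(2,5-dihydroxyphenyl)-2-oxoethyl]-6-[(3E)-5-hydroxy-4-methylpent-3-en-1-yl]-2,3,4,7-tetrahydrooxepine-2-carboxylic acid (CNP0570804.1) | C/C(=C\CCC1=CCC[C@@](CC(=O)c2cc(O)ccc2O)(C(=O)O)OC1)CO | target

**Step count**
Total: 14 steps. Longest linear sequence: 12 steps (steps 1–3, then 6–14, from 1); the chiral branch from 9 is 11 steps.

**Three steps most likely to fail**

Step 10 (seven-membered NHK closure with a ketone in the molecule) is the main risk: oligomerisation, or attack at the ketone through a six-membered transition state. The fallback closes the same C5–C6 bond by nickel-catalysed reductive alkyne–aldehyde cyclisation. It sets out from 18: O-alkylation with propargyl bromide (NaH, DMF) gives 2-(trimethylsilyl)ethyl (2R)-2-{2-[2,5-bis(triisopropylsilyloxy)phenyl]prop-2-en-1-yl}-2-(prop-2-yn-1-yloxy)hex-5-enoate F6. The OsO4/NaIO4 cleavage of step 9 then gives 2-(trimethylsilyl)ethyl (2R)-2-{2-[2,5-bis(triisopropylsilyloxy)phenyl]-2-oxoethyl}-5-oxo-2-(prop-2-yn-1-yloxy)pentanoate F7; the alkyne is inert to these conditions. Ni(cod)2/IMes with Et3SiH in THF closes the ring at the proximal alkyne carbon to 2-(trimethylsilyl)ethyl (2R)-2-{2-[2,5-bis(triisopropylsilyloxy)phenyl]-2-oxoethyl}-6-methylidene-5-(triethylsilyloxy)oxepane-2-carboxylate F8. PPTS in MeOH removes the triethylsilyl group and the route is rejoined at 22.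

Step 4 (one-pot lactone reduction and methylenation on an unprotected acid) may over-reduce or give a poorly extractable product. The fallback uses lipophilic ester intermediates and sets out from 9. Isobutene with catalytic H2SO4 gives tert-butyl (2S)-5-oxooxolane-2-carboxylate F1. DIBAL-H (1.1 equiv, −78 °C) reduces the lactone selectively to tert-butyl (2S)-5-hydroxyoxolane-2-carboxylate F2. Ph3P=CH2 gives tert-butyl (2S)-2-hydroxyhex-5-enoate F3, and TFA in CH2Cl2 cleaves the ester to come back at 12.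

Step 6 (creation of the quaternary centre with a bulky ortho-silyloxy arylallyl bromide and a thermally fragile enolate) may stall. The fallback builds the aryl–alkene bond by cross-coupling after the alkylation and sets out from 14. Enolate 15 is alkylated with the small electrophile 19 to give (2S,5R)-5-(2-bromoprop-2-en-1-yl)-5-(but-3-en-1-yl)-2-tert-butyl-1,3-dioxolan-4-one F4. Grignard reagent 5 is transmetallated with ZnCl2 to [2,5-bis(triisopropylsilyloxy)phenyl]zinc chloride F5. Negishi coupling of F4 with F5 (Pd(PPh3)4, THF, 50 °C, base-free so the dioxolanone survives) comes back at 16.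

**Further compounds**
F1 | step 4 | tert-butyl (2S)-5-oxooxolane-2-carboxylate | CC(C)(C)OC(=O)[C@@H]1CCC(=O)O1
F2 | step 4 | tert-butyl (2S)-5-hydroxyoxolane-2-carboxylate (anomers) | CC(C)(C)OC(=O)[C@@H]1CCC(O)O1
F3 | step 4 | tert-butyl (2S)-2-hydroxyhex-5-enoate | C=CCC[C@H](O)C(=O)OC(C)(C)C
F4 | step 6 | (2S,5R)-5-(2-bromoprop-2-en-1-yl)-5-(but-3-en-1-yl)-2-tert-butyl-1,3-dioxolan-4-one | C=CCC[C@]1(CC(Br)=C)O[C@H](C(C)(C)C)OC1=O
F5 | step 6 | [2,5-bis(triisopropylsilyloxy)phenyl]zinc chloride | Cl[Zn]c1cc(O[Si](C(C)C)(C(C)C)C(C)C)ccc1O[Si](C(C)C)(C(C)C)C(C)C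
F6 | step 10 | 2-(trimethylsilyl)ethyl (2R)-2-{2-[2,5-bis(triisopropylsilyloxy)phenyl]prop-2-en-1-yl}-2-(prop-2-yn-1-yloxy)hex-5-enoate | C=CCC[C@@](OCC#C)(CC(=C)c1cc(O[Si](C(C)C)(C(C)C)C(C)C)ccc1O[Si](C(C)C)(C(C)C)C(C)C)C(=O)OCC[Si](C)(C)C
F7 | step 10 | 2-(trimethylsilyl)ethyl (2R)-2-{2-[2,5-bis(triisopropylsilyloxy)phenyl]-2-oxoethyl}-5-oxo-2-(prop-2-yn-1-yloxy)pentanoate | O=CCC[C@@](OCC#C)(CC(=O)c1cc(O[Si](C(C)C)(C(C)C)C(C)C)ccc1O[Si](C(C)C)(C(C)C)C(C)C)C(=O)OCC[Si](C)(C)C
F8 | step 10 | 2-(trimethylsilyl)ethyl (2R)-2-{2-[2,5-bis(triisopropylsilyloxy)phenyl]-2-oxoethyl}-6-methylidene-5-(triethylsilyloxy)oxepane-2-carboxylate (C5 epimers) | CC[Si](CC)(CC)OC1CC[C@@](CC(=O)c2cc(O[Si](C(C)C)(C(C)C)C(C)C)ccc2O[Si](C(C)C)(C(C)C)C(C)C)(C(=O)OCC[Si](C)(C)C)OCC1=C
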